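**Assumption:** 1, 2, 6 and 9 are bought as benzyl ethers (catalogue compounds); primed locants denote the lower unit; dry HCl is the condensing acid, so 14 is a chloride.

## Structural features

The target is a biflavanoid in which two chroman units are joined by a single bond from C4 of the upper ring C to C8' of the lower ring A'. The upper unit (rings A, C and B) is a 7-hydroxychroman with a catechol ring B at C2 and no oxygen at C3 or C5. The lower unit (rings A', C' and B') is epigallocatechin, a 5',7'-dihydroxychroman with a pyrogallol ring B' at C2' and a hydroxyl at C3'. C2 (S) and C4 (R) are 1,3-related and trans in ring C, C2' (R) and C3' (R) are adjacent and cis in ring C', and the C4–C8' bond insulates one pair from the other. The fragile parts are the nine phenols (the pyrogallol ring B' above all), the two benzylic aryl ethers C2–O1 and C2'–O1', and the doubly benzylic C4. The real difficulty is to tie the absolute configuration of the lower pair to that of the upper pair while placing the interflavan bond at C8' and not at C6'. The key step uses the fact that ring C' (O1', C2', C3', C4', C4a', C8a') is the reduced form of a 3-oxygenated pyrylium ring: its C3'–C4' and O1'–C2' bonds can be made from a formyl carbon on C4a', a phenolic oxygen on C8a' and an α-oxygenated aryl ketone, and in the aldehyde used the oxygen beside C8' is the only one left free.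

## Logic of the disconnections

**16 back to 14.** The C–H bonds at C2', C3' and C4' are removed and the nine O–H bonds become O–benzyl. The lower unit then has no stereocentre, and all hydroxyls carry one kind of group that the reduction itself removes. The forward step must add hydrogen to C2' and C3' from one face (cis). It has no handle on which face, so 16 must be separated from its (2'S,3'S) isomer; 15 lies on the way and is not isolated.

**14 back to 8 and 12.** The cut is at C3'–C4' and O1'–C2'. It divides the molecule into two pieces of similar size and removes ring C'. The forward step needs a single free hydroxyl ortho to the formyl group of 8, placed beside the carbon that carries the upper unit. It also needs an acid that leaves C2–O1 and C4–C8' alone. Uniform benzyl protection makes any acid-induced loss of a benzyl group harmless, and 13 is passed through without isolation.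

**8 back to 7.** The bond from the formyl carbon to the future C4a' is cut. The free hydroxyl of 7 is then the directing group, so no separate protecting-group step is needed. The forward step must formylate only ortho to that hydroxyl, not at the carbon between the two benzyloxy groups.

**7 back to 5 and 6.** The C4–C8' bond is cut. C4 is benzylic and its ring carbon stands para to the 7-oxygen and ortho to O1, so it is a natural cation; 6 is an electron-rich arene with a free hydroxyl. The forward step must attack ortho to that hydroxyl and trans to the aryl group at C2, without epimerising C2.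

**5 back to 4.** The C4–H bond is cut. The carbinol is only a leaving group in waiting, but its formation is the point where the enantiomers of 4 are told apart. The catalyst must reduce the (2S) ketone and leave the (2R) ketone.

**4 back to 3, then 1 and 2.** O1–C2 is cut (conjugate addition), then C2–C3 (aldol condensation). Both forward steps are simple; C2 is formed racemic.

**12 back to 11, then 9 (through 10).** The C2'–C3' bond of the future ring is cut between the carbonyl carbon and the benzyloxymethyl carbon, then the amide C–N bond. The forward step must stop after one addition of the carbanion.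

## Other disconnections considered

**Alternative 1:** The cut is at O1–C2 and C3–C4 of the upper ring C. The diarylmethanol A1, which carries the protected lower unit on its carbinol carbon, is dehydrated by a bulky binaphthyl phosphoric acid to the ortho-quinone methide A2. This adds ethyl vinyl ether A3 in a hetero-Diels–Alder reaction to give the 2-ethoxychroman A4.
- In favour: the lower unit comes intact from natural epigallocatechin A5, so C2' and C3' are never in question. On this point the alternative is better than the chosen plan. Ring closure is pericyclic and only weakly acidic, and C4 is set as the ring forms.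
- Against: A4 has ethoxy, not the catechol ring, at C2. Ring B must be introduced later at an oxocarbenium ion, with C2 controlled only by C4; the chosen plan fixes C2 early and is better there. The methide carbon of A2 bears a crowded aryl group with its own stereocentres, so the catalyst works in a matched or mismatched setting. A1 needs a metalated C8' on the protected lower unit, where C6' competes.
- Step economy: about equal to the chosen plan.

**Alternative 2:** The cut is at C4–C4a and C4–C8' in one operation. BF3·OEt2 cyclises the (S)-aldehyde A6 onto its benzyloxyphenoxy ring, the carbinol ionises in the same flask, and free A5 captures the cation to give A7.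
- In favour: it is the shortest route. The lower stereocentres come from the chiral pool, and only three benzyl ethers remain to be removed. On step economy and on the lower-unit configuration it is better than the chosen plan.
- Against: free A5 offers C6' as well as C8', and A7 is itself a nucleophile, so regiochemistry rests on a kinetic preference and oligomers can form. In the chosen plan the 4→8 bond is fixed by the constitution of 8, which is better. The benzylic aryl ether of A6 sits next to the Lewis acid and can ionise, a risk equal to that of step 4 here.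

**Alternative 3:** The cut is in ring A' (C8'–C8a', C6'–C7', C4a'–C8a'). Heating the cyclobutenone A8 with the siloxyalkyne A9 gives the phenol A10 through a vinylketene, cycloaddition and two electrocyclic steps.
- In favour: the mechanism places the free hydroxyl beside the carbon that bears the upper unit, so there is no ortho or para question. This is better than step 4 of the chosen plan. The conditions are thermal and acid-free, and the oxygens come out differentiated.
- Against: the C4–C8' bond and the trans relation of C2 and C4 must already exist in A9, which is long to make. A8 is sensitive. A10 still lacks ring C' and would need the same formylation and pyrylium closure, so the facial problem of the reduction is unchanged (equal to the chosen plan). Step economy is worse.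

Key step: step 8

## Route

**Step 1**
Reactants: 1 1-[4-(benzyloxy)-2-hydroxyphenyl]ethanone; 2 3,4-bis(benzyloxy)benzaldehyde
Product: 3 (E)-1-[4-(benzyloxy)-2-hydroxyphenyl]-3-[3,4-bis(benzyloxy)phenyl]prop-2-en-1-one
Conditions: KOH (50% aq), EtOH–THF, rt, 48 h; then dilute HCl
Reagents that add atoms: none
Why: Claisen–Schmidt (crossed aldol) condensation; 2 has no α-hydrogen, the methyl ketone of 1 still enolises as its phenoxide, and loss of water gives the conjugated E-enone; benzyl ethers are inert to aqueous base.

**Step 2**
Reactants: 3 the chalcone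
Product: 4 rac-7-(benzyloxy)-2-[3,4-bis(benzyloxy)phenyl]chroman-4-one
Conditions: NaOAc, EtOH, reflux
Reagents that add atoms: none
Why: Intramolecular oxa-Michael addition (6-endo-trig) of the phenoxide to the enone closes ring C; C2 is formed racemic on purpose, and unreacted 3 is returned to the step because the reaction is an equilibrium.

**Step 3**
Reactants: 4 the racemic flavanone
Product: 5 (2S,4S)-7-(benzyloxy)-2-[3,4-bis(benzyloxy)phenyl]chroman-4-ol (2,4-cis)
Conditions: RuCl(p-cymene)[(S,S)-TsDPEN] (1 mol%; TsDPEN = N-tosyl-1,2-diphenylethylenediamine), HCO2H–Et3N (5:2), EtOAc, rt, to about half conversion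
Reagents that add atoms: none
Why: Noyori asymmetric transfer hydrogenation run as a kinetic resolution: the (S,S)-catalyst delivers hydride to the face that gives the (4S)-carbinol, and only in (2S)-4 is that also the face anti to the equatorial C2 aryl group, so this enantiomer should be reduced much faster to the cis alcohol; the (2R)-ketone is recovered and can be racemised through 3 under the conditions of step 2. The C4 carbinol is only a handle and is given up as water in step 4.

**Step 4**
Reactants: 5 the (2S,4S)-flavan-4-ol; 6 3,5-bis(benzyloxy)phenol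
Product: 7 3,5-bis(benzyloxy)-2-[(2S,4R)-7-(benzyloxy)-2-[3,4-bis(benzyloxy)phenyl]chroman-4-yl]phenol (2,4-trans)
Conditions: BF3·OEt2 (0.3 equiv), CH2Cl2, −30 to 0 °C; the phenol in excess, recovered
Reagents that add atoms: none
Why: Friedel–Crafts alkylation of a phenol by a benzylic alcohol: BF3 ionises the C4–OH bond of 5, the hydroxyl leaving as water, to a cation stabilised by O1 and the 7-benzyloxy group. 6 should attack through a carbon ortho to its hydroxyl (two equivalent sites, each less crowded than the carbon between the benzyloxy groups; O-alkylation is reversible) and on the face of the half-chair opposite the equatorial C2 aryl group, which sets C4 as (R), trans to C2. A threefold excess of 6 suppresses double alkylation and is recovered unchanged.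

**Step 5**
Reactants: 7 the arylated phenol
Product: 8 4,6-bis(benzyloxy)-3-[(2S,4R)-7-(benzyloxy)-2-[3,4-bis(benzyloxy)phenyl]chroman-4-yl]-2-hydroxybenzaldehyde
Conditions: MgCl2, Et3N, (CH2O)n, THF, reflux; then 1 M HCl
Reagents that add atoms: paraformaldehyde (formaldehyde), C=O
Why: Magnesium-mediated ortho-formylation of a phenol (Casnati–Skattebøl): the magnesium phenoxide delivers formaldehyde only to its one free ortho carbon (the future C4a'), and a second equivalent of formaldehyde takes up hydride in an Oppenauer-type transfer; the carbon between the two benzyloxy groups is not reached and no stereocentre is touched.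

**Step 6**
Reactants: 9 3,4,5-tris(benzyloxy)benzoic acid
Product: 11 N-methoxy-N-methyl-3,4,5-tris(benzyloxy)benzamide, via acyl imidazolide 10 (not isolated)
Conditions: CDI, THF, rt; then MeNHOMe·HCl, rt
Reagents that add atoms: N,O-dimethylhydroxylamine hydrochloride, CNOC.Cl; 1,1'-carbonyldiimidazole, O=C(n1ccnc1)n1ccnc1 (its imidazolyl group is in 10 only)
Why: Amide formation through an acyl imidazolide; CDI activates the acid with loss of CO2, and the hydrochloride supplies the amine while protonating imidazole, which makes 10 more reactive.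

**Step 7**
Reactants: 11 the N-methoxy-N-methyl amide
Product: 12 2-(benzyloxy)-1-[3,4,5-tris(benzyloxy)phenyl]ethanone
Conditions: Bu3SnCH2OBn, n-BuLi, THF, −78 °C; then 11, −78 to −40 °C; NH4Cl aq
Reagents that add atoms: tributyl[(benzyloxy)methyl]stannane, CCCC[Sn](CCCC)(CCCC)COCc1ccccc1
Why: Weinreb ketone synthesis with an α-alkoxy organolithium made by tin–lithium exchange; the amide takes up one equivalent only because the adduct stays chelated until the quench, and at −78 °C the carbanion should not undergo Wittig rearrangement.

**Step 8**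
Reactants: 8 the salicylaldehyde; 12 the α-benzyloxy ketone
Product: 14 3,5,7-tris(benzyloxy)-8-[(2S,4R)-7-(benzyloxy)-2-[3,4-bis(benzyloxy)phenyl]chroman-4-yl]-2-[3,4,5-tris(benzyloxy)phenyl]chromenylium chloride, via aldol enone 13 (not isolated)
Conditions: HCl (g), EtOAc, 0 °C to rt, 2–3 d; Et2O to complete precipitation
Reagents that add atoms: hydrogen chloride, Cl (the chloride counter-ion)
Why: This is a Robinson anthocyanidin synthesis. HCl enolises 12 and activates the formyl group of 8; aldol addition and loss of water give 13 and with it the C3'–C4' bond. In acid the enone reaches the geometry in which the phenolic oxygen can add to the protonated ketone carbon (6-exo-trig), giving a cyclic hemiketal (O1'–C2'); loss of its hydroxyl as a second molecule of water, driven by aromatisation, closes ring C' as the pyrylium ring of 14. No stereocentre is formed, and C2 and C4 take no part. The selectivity that matters is the direction of ring closure: the formyl group of 8 has a single free ortho hydroxyl, the one beside the carbon carrying the upper unit, so that carbon must become C8'. The second requirement is that the acid spares the upper unit: without an oxygen at C5 the C4 cation is poorly stabilised, so the C4–C8' bond should not ionise, and the C2–O1 aryl alkyl ether is weakly basic. Precipitation of 14 should pull both condensations forward, and a benzyl ether lost from the cationic ring would not matter because step 9 removes all nine.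

**Step 9**
Reactants: 14 the nonabenzyl flavylium chloride
Product: 16 (2R,3R)-8-[(2S,4R)-2-(3,4-dihydroxyphenyl)-7-hydroxychroman-4-yl]-2-(3,4,5-trihydroxyphenyl)chroman-3,5,7-triol, via free flavylium chloride 15 (not isolated)
Conditions: H2 (1 atm), Pd(OH)2/C, THF–MeOH, 0.1% HCl, rt; then PtO2, H2 (3 atm), rt; preparative reversed-phase HPLC
Reagents that add atoms: none
Why: Hydrogenolysis over Pd(OH)2/C removes the nine benzyl ethers to give 15, and heterogeneous hydrogenation over platinum then adds two equivalents of H2 to the pyrylium ring (the known catalytic reduction of 3-hydroxyflavylium salts to 2,3-cis-flavan-3-ols); the hydrogens at C2' and C3' come from one catalyst face, hence cis. Nothing in 15 reliably shields one face of ring C', so 16 is expected together with its (2'S,3'S) isomer; these are diastereomers through the fixed (2S,4R) upper unit and are parted by HPLC, while the acid keeps 15 in the pyrylium form and C2 and C4 are untouched.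

## Compound list

1 | 1-[4-(benzyloxy)-2-hydroxyphenyl]ethanone | CC(=O)c1ccc(OCc2ccccc2)cc1O | starting material
2 | 3,4-bis(benzyloxy)benzaldehyde | O=Cc1ccc(OCc2ccccc2)c(OCc2ccccc2)c1 | starting material
3 | (E)-1-[4-(benzyloxy)-2-hydroxyphenyl]-3-[3,4-bis(benzyloxy)phenyl]prop-2-en-1-one | O=C(/C=C/c1ccc(OCc2ccccc2)c(OCc2ccccc2)c1)c1ccc(OCc2ccccc2)cc1O | intermediate
4 | rac-7-(benzyloxy)-2-[3,4-bis(benzyloxy)phenyl]chroman-4-one | O=C1CC(c2ccc(OCc3ccccc3)c(OCc3ccccc3)c2)Oc2cc(OCc3ccccc3)ccc21 | intermediate
5 | (2S,4S)-7-(benzyloxy)-2-[3,4-bis(benzyloxy)phenyl]chroman-4-ol | c1ccccc1COc1ccc2c(c1)O[C@H](c1ccc(OCc3ccccc3)c(OCc3ccccc3)c1)C[C@@H]2O | intermediate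
6 | 3,5-bis(benzyloxy)phenol | Oc1cc(OCc2ccccc2)cc(OCc2ccccc2)c1 | starting material
7 | 3,5-bis(benzyloxy)-2-[(2S,4R)-7-(benzyloxy)-2-[3,4-bis(benzyloxy)phenyl]chroman-4-yl]phenol | c1ccccc1COc1ccc2c(c1)O[C@H](c1ccc(OCc3ccccc3)c(OCc3ccccc3)c1)C[C@H]2c1c(O)cc(OCc2ccccc2)cc1OCc1ccccc1 | intermediate
8 | 4,6-bis(benzyloxy)-3-[(2S,4R)-7-(benzyloxy)-2-[3,4-bis(benzyloxy)phenyl]chroman-4-yl]-2-hydroxybenzaldehyde | c1ccccc1COc1ccc2c(c1)O[C@H](c1ccc(OCc3ccccc3)c(OCc3ccccc3)c1)C[C@H]2c1c(OCc2ccccc2)cc(OCc2ccccc2)c(C=O)c1O | intermediate
9 | 3,4,5-tris(benzyloxy)benzoic acid | OC(=O)c1cc(OCc2ccccc2)c(OCc2ccccc2)c(OCc2ccccc2)c1 | starting material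
10 | 1-[3,4,5-tris(benzyloxy)benzoyl]imidazole | O=C(n1ccnc1)c1cc(OCc2ccccc2)c(OCc2ccccc2)c(OCc2ccccc2)c1 | intermediate
11 | N-methoxy-N-methyl-3,4,5-tris(benzyloxy)benzamide | CON(C)C(=O)c1cc(OCc2ccccc2)c(OCc2ccccc2)c(OCc2ccccc2)c1 | intermediate
12 | 2-(benzyloxy)-1-[3,4,5-tris(benzyloxy)phenyl]ethanone | O=C(COCc1ccccc1)c1cc(OCc2ccccc2)c(OCc2ccccc2)c(OCc2ccccc2)c1 | intermediate
13 | 2-(benzyloxy)-3-{4,6-bis(benzyloxy)-3-[(2S,4R)-7-(benzyloxy)-2-[3,4-bis(benzyloxy)phenyl]chroman-4-yl]-2-hydroxyphenyl}-1-[3,4,5-tris(benzyloxy)phenyl]prop-2-en-1-one (alkene geometry not fixed) | c1ccccc1COc1ccc2c(c1)O[C@H](c1ccc(OCc3ccccc3)c(OCc3ccccc3)c1)C[C@H]2c1c(OCc2ccccc2)cc(OCc2ccccc2)c(C=C(OCc2ccccc2)C(=O)c2cc(OCc3ccccc3)c(OCc3ccccc3)c(OCc3ccccc3)c2)c1O | intermediate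
14 | 3,5,7-tris(benzyloxy)-8-[(2S,4R)-7-(benzyloxy)-2-[3,4-bis(benzyloxy)phenyl]chroman-4-yl]-2-[3,4,5-tris(benzyloxy)phenyl]chromenylium chloride | c1ccccc1COc1ccc2c(c1)O[C@H](c1ccc(OCc3ccccc3)c(OCc3ccccc3)c1)C[C@H]2c1c(OCc2ccccc2)cc(OCc2ccccc2)c2cc(OCc3ccccc3)c(-c3cc(OCc4ccccc4)c(OCc4ccccc4)c(OCc4ccccc4)c3)[o+]c12.[Cl-] | intermediate
15 | 8-[(2S,4R)-2-(3,4-dihydroxyphenyl)-7-hydroxychroman-4-yl]-3,5,7-trihydroxy-2-(3,4,5-trihydroxyphenyl)chromenylium chloride | Oc1ccc2c(c1)O[C@H](c1ccc(O)c(O)c1)C[C@H]2c1c(O)cc(O)c2cc(O)c(-c3cc(O)c(O)c(O)c3)[o+]c12.[Cl-] | intermediate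
16 | (2R,3R)-8-[(2S,4R)-2-(3,4-dihydroxyphenyl)-7-hydroxychroman-4-yl]-2-(3,4,5-trihydroxyphenyl)chroman-3,5,7-triol | Oc1ccc2c(c1)O[C@H](c1ccc(O)c(O)c1)C[C@H]2c1c(O)cc(O)c2c1O[C@H](c1cc(O)c(O)c(O)c1)[C@H](O)C2 | target

## Step count and least certain steps

Total step count: 9. Longest linear sequence: 7 steps (steps 1, 2, 3, 4, 5, 8, 9); steps 6 and 7 form the side branch.

**Step 8 (key step).** The condensation may stall, because the formyl group of 8 is flanked by two donor oxygens and is weakly electrophilic, and its neighbouring hydroxyl is crowded by the upper unit. Long exposure to HCl may also open the C2–O1 ether and erode the configuration at C2. The fallback separates the two bond formations. It sets out from 11 and 8 and returns at 14. Lithiated diethyl (benzyloxymethyl)phosphonate is acylated by 11 to give the racemic β-keto phosphonate diethyl {1-(benzyloxy)-2-oxo-2-[3,4,5-tris(benzyloxy)phenyl]ethyl}phosphonate F1. A Horner–Wadsworth–Emmons olefination of 8 with F1 (Ba(OH)2, wet THF) gives 13 as an isolated enone. Brief treatment with HCl in AcOH–EtOAc then closes the pyrylium ring to 14 with loss of water.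

**Step 9.** Hydrogen delivery without facial discrimination is inherent and is expected to cost roughly half of the material. Poor chromatographic resolution of the two free-phenol diastereomers, air oxidation of the pyrogallol ring during handling, and hydrogenolytic opening at C2'–O1' can cost more. The fallback sets out from 14 and returns at 16. After the hydrogenation of 14 as in step 9, the crude product is acetylated (Ac2O, pyridine) to the nona-O-acetyl derivative F2 of 16 and to the corresponding derivative of its (2'S,3'S) isomer. These are separated on silica gel as stable, non-polar compounds. K2CO3 in degassed MeOH at 0 °C, followed by an acidic resin, then gives 16. This eases the separation and the handling; it does not cure the lack of facial control, which only a lower unit from the chiral pool would.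

**Step 4.** The cation may also attack the carbon para to the hydroxyl of 6 (between the benzyloxy groups), alkylate twice, or lose part of its trans preference; BF3 may also ionise C2–O1. The fallback sets out from 5 and returns at 8, replacing steps 4 and 5. 5 is condensed with a large excess of phloroglucinol, whose ring carbons are all equivalent, to give 2-[(2S,4R)-7-(benzyloxy)-2-[3,4-bis(benzyloxy)phenyl]chroman-4-yl]benzene-1,3,5-triol F3. Vilsmeier–Haack formylation (POCl3, DMF, then water) can only enter one of two equivalent carbons and gives the trihydroxybenzaldehyde F4. K2CO3 with two equivalents of benzyl bromide should then etherify the hydroxyl para to the formyl group and the less hindered of the two hydrogen-bonded ortho hydroxyls, which leaves the one beside the upper unit free, as in 8.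

**Step 3.** Hydride transfer may be slow, because the 7-alkoxy group makes the ketone a vinylogous ester, and the discrimination between the enantiomers may fade as conversion is pushed. The fallback sets out from 4 and returns at 5. NaBH4 in MeOH–THF reduces 4 to the racemic cis alcohol rac-(2S*,4S*)-7-(benzyloxy)-2-[3,4-bis(benzyloxy)phenyl]chroman-4-ol F5. A lipase (Candida antarctica lipase B, vinyl acetate, toluene) then acetylates one enantiomer. By the usual lipase preference for the (R)-carbinol of aryl alkyl carbinols, the (2R,4R) alcohol should be esterified and 5 left as the free alcohol.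

## Further compounds

F1 | step 8 | diethyl {1-(benzyloxy)-2-oxo-2-[3,4,5-tris(benzyloxy)phenyl]ethyl}phosphonate (racemic) | CCOP(=O)(OCC)C(OCc1ccccc1)C(=O)c1cc(OCc2ccccc2)c(OCc2ccccc2)c(OCc2ccccc2)c1
F2 | step 9 | nonaacetate of 16 | CC(=O)Oc1ccc2c(c1)O[C@H](c1ccc(OC(C)=O)c(OC(C)=O)c1)C[C@H]2c1c(OC(C)=O)cc(OC(C)=O)c2c1O[C@H](c1cc(OC(C)=O)c(OC(C)=O)c(OC(C)=O)c1)[C@H](OC(C)=O)C2
F3 | step 4 | 2-[(2S,4R)-7-(benzyloxy)-2-[3,4-bis(benzyloxy)phenyl]chroman-4-yl]benzene-1,3,5-triol | c1ccccc1COc1ccc2c(c1)O[C@H](c1ccc(OCc3ccccc3)c(OCc3ccccc3)c1)C[C@H]2c1c(O)cc(O)cc1O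
F4 | step 4 | 3-[(2S,4R)-7-(benzyloxy)-2-[3,4-bis(benzyloxy)phenyl]chroman-4-yl]-2,4,6-trihydroxybenzaldehyde | c1ccccc1COc1ccc2c(c1)O[C@H](c1ccc(OCc3ccccc3)c(OCc3ccccc3)c1)C[C@H]2c1c(O)cc(O)c(C=O)c1O
F5 | step 3 | rac-(2S*,4S*)-7-(benzyloxy)-2-[3,4-bis(benzyloxy)phenyl]chroman-4-ol (racemate; the (2S,4S) enantiomer is written) | c1ccccc1COc1ccc2c(c1)O[C@H](c1ccc(OCc3ccccc3)c(OCc3ccccc3)c1)C[C@@H]2O
A1 | alternative 1 | [4-(benzyloxy)-2-hydroxyphenyl][(2R,3R)-3,5,7-tris(benzyloxy)-2-[3,4,5-tris(benzyloxy)phenyl]chroman-8-yl]methanol (carbinol carbon unassigned) | OC(c1ccc(OCc2ccccc2)cc1O)c1c(OCc2ccccc2)cc(OCc2ccccc2)c2c1O[C@H](c1cc(OCc3ccccc3)c(OCc3ccccc3)c(OCc3ccccc3)c1)[C@H](OCc1ccccc1)C2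
A2 | alternative 1 | 3-(benzyloxy)-6-{[(2R,3R)-3,5,7-tris(benzyloxy)-2-[3,4,5-tris(benzyloxy)phenyl]chroman-8-yl]methylidene}cyclohexa-2,4-dien-1-one | O=C1C=C(OCc2ccccc2)C=CC1=Cc1c(OCc2ccccc2)cc(OCc2ccccc2)c2c1O[C@H](c1cc(OCc3ccccc3)c(OCc3ccccc3)c(OCc3ccccc3)c1)[C@H](OCc1ccccc1)C2
A3 | alternative 1 | ethyl vinyl ether | C=COCC
A4 | alternative 1 | (4R)-7-(benzyloxy)-2-ethoxy-4-[(2R,3R)-3,5,7-tris(benzyloxy)-2-[3,4,5-tris(benzyloxy)phenyl]chroman-8-yl]chroman (acetal carbon unassigned) | c1ccccc1COc1ccc2c(c1)OC(OCC)C[C@H]2c1c(OCc2ccccc2)cc(OCc2ccccc2)c2c1O[C@H](c1cc(OCc3ccccc3)c(OCc3ccccc3)c(OCc3ccccc3)c1)[C@H](OCc1ccccc1)C2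
A5 | alternative 1 | (−)-epigallocatechin, (2R,3R)-2-(3,4,5-trihydroxyphenyl)chroman-3,5,7-triol | Oc1cc(O)c2c(c1)O[C@H](c1cc(O)c(O)c(O)c1)[C@H](O)C2
A6 | alternative 2 | (3S)-3-[3-(benzyloxy)phenoxy]-3-[3,4-bis(benzyloxy)phenyl]propanal | O=CC[C@H](Oc1cccc(OCc2ccccc2)c1)c1ccc(OCc2ccccc2)c(OCc2ccccc2)c1
A7 | alternative 2 | (2R,3R)-8-[(2S,4R)-7-(benzyloxy)-2-[3,4-bis(benzyloxy)phenyl]chroman-4-yl]-2-(3,4,5-trihydroxyphenyl)chroman-3,5,7-triol | c1ccccc1COc1ccc2c(c1)O[C@H](c1ccc(OCc3ccccc3)c(OCc3ccccc3)c1)C[C@H]2c1c(O)cc(O)c2c1O[C@H](c1cc(O)c(O)c(O)c1)[C@H](O)C2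
A8 | alternative 3 | 3-(benzyloxy)cyclobut-2-en-1-one | O=C1C=C(OCc2ccccc2)C1
A9 | alternative 3 | {[(2S,4S)-7-(benzyloxy)-2-[3,4-bis(benzyloxy)phenyl]chroman-4-yl]ethynyloxy}tri(propan-2-yl)silane (2,4-trans) | c1ccccc1COc1ccc2c(c1)O[C@H](c1ccc(OCc3ccccc3)c(OCc3ccccc3)c1)C[C@H]2C#CO[Si](C(C)C)(C(C)C)C(C)C
A10 | alternative 3 | 5-(benzyloxy)-2-[(2S,4R)-7-(benzyloxy)-2-[3,4-bis(benzyloxy)phenyl]chroman-4-yl]-3-[tri(propan-2-yl)silyloxy]phenol | c1ccccc1COc1ccc2c(c1)O[C@H](c1ccc(OCc3ccccc3)c(OCc3ccccc3)c1)C[C@H]2c1c(O)cc(OCc2ccccc2)cc1O[Si](C(C)C)(C(C)C)C(C)C
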